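(The constants used here are invented; the result is computed.)

When this flask's catalyst turned over slowly, I asked where the catalyst was sitting.

starting material 5.0 × 10⁻⁴ M; capture agent 0.0250 mM; free catalyst 2.5 µM

    starting material + free catalyst ⇌ catalyst intermediate A (K1 = 6100 /M, k1 = 9.2 × 10⁵ /M/s)
    catalyst intermediate A → catalyst intermediate B (k2 = 94 /s)
    catalyst intermediate B ⇌ free catalyst + product (K3 = 9.2 × 10⁻⁴ M, k3 = 41 /s)
    catalyst intermediate A + capture agent → trapped intermediate (k4 = 59000 /M/s)
    starting material + catalyst intermediate B ⇌ idle complex, settled at all times (K5 = 4100 /M)

- a species is counted by the starting material in it: one idle complex counts as two
- what is bound to the catalyst counts as converted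
- charge of starting material (flask): 5.0 × 10⁻⁴ M

1. the form that holds most of the catalyst when 5.0% of the starting material are converted (trapped intermediate / catalyst intermediate B / catalyst intermediate A / idle complex / free catalyst)
2. its share of the catalyst then

I worked with the fraction left, not the fraction made. At 5.0% conversion, 95.0% of the charge remained, so c(starting material) was 0.475 mM. Multiplying by the balance constant 4100 /M gave 1.95, the parking ratio: idle complex per catalyst intermediate B at balance. This is substrate inhibition.

I took the round as steady and dropped the return of product. Per free catalyst, that gave 1.77 of catalyst intermediate A and 4.07 of catalyst intermediate B. The parking ratio then gave 7.94 of idle complex, and these forms summed to 14.8 with the free catalyst. By this reckoning idle complex held 53.7% of the untrapped catalyst.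

With c(capture agent) taken at its charge, a pseudo-first-order loss, trapping ran at 1.57% of the rate of the second step. I let the whole converted amount pass that step, though bound forms count in it too, which put 15.7% of the catalyst in trapped intermediate. My answer was idle complex at 45.2%.

Then I took each feature away by hand, letting the rate follow catalyst intermediate B. With the first step one-way, catalyst intermediate A per free catalyst rose to 4.58.

| Taken away | Rate multiple by hand |
|---|---|
| parking | 2.16 |
| trapping | 1.19 |
| return in the first step | 1.04 |

The forecast named idle complex at 46%, slightly above mine, reasoning that “the idle complex is about 54% of the active catalyst”.

The flask gave idle complex at 46.1%, with that conversion reached at 0.850 s. The reading of idle complex per catalyst intermediate B was 1.95, beside my parking ratio of 1.95.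

Without trapping the rate was 1.17 times the actual one, and with the first step one-way it was 1.05 times. The flask's rate was held down mainly because starting material parked catalyst intermediate B as idle complex. Without that parking, the rate at 5.0% conversion was 2.15 times the actual one.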